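**Plan** (2H-chromene numbering of the target: O1, C2, C3, C4, C4a, C5(OH), C6(acyl), C7(=O), C8(CH3)2, C8a)
1. Retrosynthesis: remove the acyl group from C6 (C-acylation of a 1,3-dione); return C3=C4 and the O1–C2 bond to a 2,3-epoxygeranyl side chain on C4a; then cut two bonds of the carbocycle at once, C8a–C4a and C5–C6.
2. These two cuts leave a two-carbon ynol ether (C4a–C5, carrying the side chain) and a four-carbon 3-ethoxy-4,4-dimethylcyclobutenone (C8a, C8, C7, C6); forward, the alkyne inserts into the C(=O)–CH bond of the four-membered ring.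
3. Enabling feature: the carbocycle has oxygen on C5, C7 and C8a and a quaternary C8(CH3)2 between C7 and C8a. This is the pattern of dimethylketene plus two ynol ethers; the sp3 C8 stops the annulation at the dienone level of the target and leaves the C8a oxygen as the only free carbonyl.
4. Ring order: carbocycle (step 4), then the pyran by 6-endo epoxide opening with that carbonyl oxygen (step 5), then C3=C4, de-ethylation and acylation.
5. Stereochemistry: C2 comes from the Sharpless epoxide of geraniol, its (3S) carbon being inverted to (2R) when the C–O bond forms; the acyl stereocentre comes from (R)-2-methylbutanoic acid.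

Key step: step 4

Assumption: (R)-2-methylbutanoic acid is purchasable enantiopure, and the quaternary C2 of the 2H-pyran does not epimerize by reversible electrocyclic ring opening below about 50 °C without strong acid, so steps 6–8 are kept within these limits.

Step 1
Reactants: 1 geraniol
Product: 2 [(2S,3S)-3-methyl-3-(4-methylpent-3-en-1-yl)oxiran-2-yl]methanol
Conditions: Ti(OiPr)4 (5 mol%), L-(+)-diethyl tartrate (6 mol%), t-BuOOH, 4 Å MS, CH2Cl2, −20 °C
Reagents that add atoms: tert-butyl hydroperoxide, CC(C)(C)OO
Why: Katsuki–Sharpless asymmetric epoxidation of the allylic alcohol; the L-(+)-tartrate titanium catalyst selects the alkene face that gives the (2S,3S)-epoxide and leaves the remote trisubstituted alkene untouched.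

Step 2
Reactants: 2 [(2S,3S)-3-methyl-3-(4-methylpent-3-en-1-yl)oxiran-2-yl]methanol; 3 ethoxyacetylene
Product: 6 (2S,3S)-2-(3-ethoxyprop-2-yn-1-yl)-3-methyl-3-(4-methylpent-3-en-1-yl)oxirane, via epoxy triflate 4 (not isolated), via lithium ethoxyacetylide 5 (not isolated)
Conditions: Tf2O, 2,6-lutidine, CH2Cl2, −78 °C; then 5 (from 3 + n-BuLi, THF, −78 °C), DMPU, −78 → −20 °C
Reagents that add atoms: none
Why: a primary triflate next to an epoxide should be displaced by a lithium acetylide in an SN2 reaction at −78 °C before the epoxide is opened, so the ynol ether is joined at C1 without touching the two stereocentres (acetylide alkylation).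

Step 3
Reactants: 7 isobutyryl chloride; 3 ethoxyacetylene
Product: 9 3-ethoxy-4,4-dimethylcyclobut-2-en-1-one, via dimethylketene 8 (not isolated)
Conditions: Et3N, Et2O, 0 °C → reflux
Reagents that add atoms: none
Why: Et3N dehydrochlorinates 7 to dimethylketene 8, which adds to the ynol ether in a thermal [2+2] cycloaddition with the ketene carbonyl carbon bonding to the unsubstituted alkyne carbon, the standard route to 3-alkoxycyclobutenones.

Step 4
Reactants: 9 3-ethoxy-4,4-dimethylcyclobut-2-en-1-one; 6 (2S,3S)-2-(3-ethoxyprop-2-yn-1-yl)-3-methyl-3-(4-methylpent-3-en-1-yl)oxirane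
Product: 13 3,5-diethoxy-6,6-dimethyl-2-{[(2S,3S)-3-methyl-3-(4-methylpent-3-en-1-yl)oxiran-2-yl]methyl}cyclohexa-2,4-dien-1-one, via vinylketene 10 (not isolated), via vinylcyclobutenone 11 (not isolated), via dienylketene 12 (not isolated)
Conditions: hν (300 nm), PhMe, 20 °C; then 80 °C
Reagents that add atoms: none
Why: Proposed new method: light opens cyclobutenone 9 by 4π electrocyclic cleavage to vinylketene 10, whose electrophilic carbonyl carbon is attacked by the nucleophilic substituted carbon of ynol ether 6 in a regioselective [2+2] cycloaddition to 11; on warming, 11 opens (4π, conrotatory) to dienylketene 12, which closes the six-membered carbocycle by thermal disrotatory 6π electrocyclization onto the dimethyl-substituted terminus. The net result is insertion of the two alkyne carbons into the C1–C2 bond of the four-membered ring, so in 13 the bond from the carbonyl carbon C1 to the side-chain carbon C2 and the bond from the ethoxy carbon C3 to the CH carbon C4 are both new, driven by release of ring strain and consumption of the ketene. The closest known reaction type is the Danheiser benzannulation of cyclobutenones with alkoxy- and siloxyalkynes; here the quaternary dimethyl carbon cannot tautomerize, so the sequence should stop at the 2,4-cyclohexadienone, the reverse of the known photochemical opening of 6,6-disubstituted cyclohexa-2,4-dienones. No stereocentre is created (the ring CH of 11 is transient) and the epoxide stereocentres are spectators. The selectivity needed is regiochemical and is secured by the polarization of the ynol ether against the ketene, while running the first stage at room temperature spares the ethyl ynol ether from retro-ene loss of ethene.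

Step 5
Reactants: 13 3,5-diethoxy-6,6-dimethyl-2-{[(2S,3S)-3-methyl-3-(4-methylpent-3-en-1-yl)oxiran-2-yl]methyl}cyclohexa-2,4-dien-1-one
Product: 14 (2R,3S)-7-ethoxy-3-hydroxy-2,8,8-trimethyl-2-(4-methylpent-3-en-1-yl)-3,4-dihydro-2H-chromen-5(8H)-one
Conditions: CSA (10 mol%), CH2Cl2 (water-saturated), 0 °C
Reagents that add atoms: water, O
Why: acid-catalysed epoxide opening with participation of the neighbouring carbonyl oxygen (the C1 carbonyl is the only free and the most nucleophilic oxygen beside the side chain) should occur at the tertiary carbon in the 6-endo mode with inversion, turning the (3S) epoxide carbon into the (2R) pyran carbon, after which water hydrolyses the ethoxy-oxocarbenium ion at the less hindered C5 with loss of ethanol.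

Step 6
Reactants: 14 (2R,3S)-7-ethoxy-3-hydroxy-2,8,8-trimethyl-2-(4-methylpent-3-en-1-yl)-3,4-dihydro-2H-chromen-5(8H)-one
Product: 15 (2R)-7-ethoxy-2,8,8-trimethyl-2-(4-methylpent-3-en-1-yl)-2H-chromen-5(8H)-one
Conditions: Burgess reagent, PhH, 45 °C
Reagents that add atoms: none
Why: Burgess dehydration (syn elimination through the sulfamate ester) can only take a hydrogen from the C4 methylene because C2 is quaternary, so the alkene should form in conjugation with the enol ether and leave the C2 stereocentre untouched.

Step 7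
Reactants: 15 (2R)-7-ethoxy-2,8,8-trimethyl-2-(4-methylpent-3-en-1-yl)-2H-chromen-5(8H)-one
Product: 16 (2R)-2,8,8-trimethyl-2-(4-methylpent-3-en-1-yl)-2H-chromene-5,7(6H,8H)-dione
Conditions: LiOH, THF/H2O, 20 °C; then AcOH to pH 5
Reagents that add atoms: lithium hydroxide, [Li+].[OH-]
Why: saponification of a vinylogous ester by conjugate addition–elimination of hydroxide, which should prefer the ethoxy-bearing C7 (its neighbour C6 carries only hydrogen) over the fully substituted enol-ether carbon C8a, and the enolate formed protects the product from further attack.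

Step 8
Reactants: 16 (2R)-2,8,8-trimethyl-2-(4-methylpent-3-en-1-yl)-2H-chromene-5,7(6H,8H)-dione; 17 (R)-2-methylbutanoic acid
Product: 19 (2R)-5-hydroxy-2,8,8-trimethyl-6-[(2R)-2-methylbutanoyl]-2-(4-methylpent-3-en-1-yl)-2H-chromen-7(8H)-one, via enol ester 18 (not isolated)
Conditions: DCC, DMAP (20 mol%), CH2Cl2, 0 → 20 °C
Reagents that add atoms: none
Why: DCC/DMAP C-acylation of a cyclic 1,3-dione (O-acylation to 18, then DMAP-catalysed O-to-C acyl migration) should place the acyl group on C6 between the two carbonyls, and the (R) acyl stereocentre comes unchanged from acid 17.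

**Compound list**
1 | geraniol | CC(C)=CCC/C(C)=C/CO | starting material
2 | [(2S,3S)-3-methyl-3-(4-methylpent-3-en-1-yl)oxiran-2-yl]methanol | OC[C@@H]1O[C@@]1(C)CCC=C(C)C | intermediate
3 | ethoxyacetylene | CCOC#C | starting material
4 | [(2S,3S)-3-methyl-3-(4-methylpent-3-en-1-yl)oxiran-2-yl]methyl trifluoromethanesulfonate | FC(F)(F)S(=O)(=O)OC[C@@H]1O[C@@]1(C)CCC=C(C)C | intermediate
5 | lithium ethoxyacetylide | [Li]C#COCC | intermediate
6 | (2S,3S)-2-(3-ethoxyprop-2-yn-1-yl)-3-methyl-3-(4-methylpent-3-en-1-yl)oxirane | CCOC#CC[C@@H]1O[C@@]1(C)CCC=C(C)C | intermediate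
7 | isobutyryl chloride | CC(C)C(Cl)=O | starting material
8 | dimethylketene | CC(C)=C=O | intermediate
9 | 3-ethoxy-4,4-dimethylcyclobut-2-en-1-one | CCOC1=CC(=O)C1(C)C | intermediate
10 | 3-ethoxy-4-methylpenta-1,3-dien-1-one | CCOC(C=C=O)=C(C)C | intermediate
11 | 3-ethoxy-4-(1-ethoxy-2-methylprop-1-en-1-yl)-2-{[(2S,3S)-3-methyl-3-(4-methylpent-3-en-1-yl)oxiran-2-yl]methyl}cyclobut-2-en-1-one (both C4 epimers) | CCOC1=C(C[C@@H]2O[C@@]2(C)CCC=C(C)C)C(=O)C1C(OCC)=C(C)C | intermediate
12 | (3E)-3,5-diethoxy-6-methyl-2-{[(2S,3S)-3-methyl-3-(4-methylpent-3-en-1-yl)oxiran-2-yl]methyl}hepta-1,3,5-trien-1-one | O=C=C(C[C@@H]1O[C@@]1(C)CCC=C(C)C)/C(OCC)=C\C(OCC)=C(C)C | intermediate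
13 | 3,5-diethoxy-6,6-dimethyl-2-{[(2S,3S)-3-methyl-3-(4-methylpent-3-en-1-yl)oxiran-2-yl]methyl}cyclohexa-2,4-dien-1-one | CCOC1=CC(OCC)=C(C[C@@H]2O[C@@]2(C)CCC=C(C)C)C(=O)C1(C)C | intermediate
14 | (2R,3S)-7-ethoxy-3-hydroxy-2,8,8-trimethyl-2-(4-methylpent-3-en-1-yl)-3,4-dihydro-2H-chromen-5(8H)-one | CCOC1=CC(=O)C2=C(O[C@](C)(CCC=C(C)C)[C@@H](O)C2)C1(C)C | intermediate
15 | (2R)-7-ethoxy-2,8,8-trimethyl-2-(4-methylpent-3-en-1-yl)-2H-chromen-5(8H)-one | CCOC1=CC(=O)C2=C(O[C@](C)(CCC=C(C)C)C=C2)C1(C)C | intermediate
16 | (2R)-2,8,8-trimethyl-2-(4-methylpent-3-en-1-yl)-2H-chromene-5,7(6H,8H)-dione | O=C1CC(=O)C2=C(O[C@](C)(CCC=C(C)C)C=C2)C1(C)C | intermediate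
17 | (R)-2-methylbutanoic acid | CC[C@@H](C)C(O)=O | starting material
18 | (2R)-2,8,8-trimethyl-2-(4-methylpent-3-en-1-yl)-7-oxo-7,8-dihydro-2H-chromen-5-yl (2R)-2-methylbutanoate | O=C1C=C(OC(=O)[C@H](C)CC)C2=C(O[C@](C)(CCC=C(C)C)C=C2)C1(C)C | intermediate
19 | (2R)-5-hydroxy-2,8,8-trimethyl-6-[(2R)-2-methylbutanoyl]-2-(4-methylpent-3-en-1-yl)-2H-chromen-7(8H)-one | CC[C@@H](C)C(=O)C1=C(O)C2=C(O[C@](C)(CCC=C(C)C)C=C2)C(C)(C)C1=O | target

**Total step count:** 8
**Longest linear sequence:** 7 (steps 1, 2, 4, 5, 6, 7, 8)

**Steps most likely to fail**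

Step 4. The gem-dimethyl cyclobutenone may open too slowly, or vinylketene 10 may be lost by a 1,5-hydrogen shift from its inward methyl group or by dimerization before the ynol ether traps it. The crowded dienylketene may also be diverted before ring closure. The fallback uses known chemistry, sets out from 6 and comes back at 13. Propanoyl chloride and 3 with Et3N should give 3-ethoxy-4-methylcyclobut-2-en-1-one F1 by the same ketene cycloaddition. F1 and 6 in toluene at 80 °C should undergo the standard aromatic benzannulation, the ring CH now being free to tautomerize, to give 3,5-diethoxy-6-methyl-2-{[(2S,3S)-3-methyl-3-(4-methylpent-3-en-1-yl)oxiran-2-yl]methyl}phenol F2. C-Methylation of the lithium phenolate of F2 (LiOtBu, MeI, PhMe) at the methyl-bearing ortho carbon, which lies between two oxygenated carbons, should dearomatize the ring to 13.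

Step 5. The carbonyl oxygen may close the five-membered ring at the secondary epoxide carbon instead of the six-membered ring at the tertiary one. The fallback sets out from 13 and comes back at 15. The five-membered closure would give (2R)-6-ethoxy-2-[(2S)-2-hydroxy-6-methylhept-5-en-2-yl]-7,7-dimethyl-2,3-dihydro-1-benzofuran-4(7H)-one F3, with the tertiary alcohol outside the ring and its configuration unchanged. SOCl2/pyridine should expand the ring through the bridged oxiranium ion: the ring oxygen displaces the activated tertiary hydroxyl with inversion and chloride opens at the secondary carbon. This gives (2R,3S)-3-chloro-7-ethoxy-2,8,8-trimethyl-2-(4-methylpent-3-en-1-yl)-3,4-dihydro-2H-chromen-5(8H)-one F4 with the same (2R) centre as 14. DBU then eliminates HCl to 15.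

Step 7. Hydroxide attack at the ethoxy-bearing carbon may be slow at a temperature the 2H-pyran tolerates, or hydroxide may add at the pyran enol-ether carbon and open the ring. The fallback sets out from 14 and comes back at 19. The ethyl group is removed before the allylic ether exists: dilute aqueous HCl in THF should hydrolyse 14 to (2R,3S)-3-hydroxy-2,8,8-trimethyl-2-(4-methylpent-3-en-1-yl)-3,4-dihydro-2H-chromene-5,7(6H,8H)-dione F5. DCC/DMAP acylation of F5 with 17 should give (2R,3S)-3,5-dihydroxy-2,8,8-trimethyl-6-[(2R)-2-methylbutanoyl]-2-(4-methylpent-3-en-1-yl)-3,4-dihydro-2H-chromen-7(8H)-one F6, the hindered secondary alcohol being left free. Burgess dehydration of F6 with excess reagent (the acidic enol consumes part of it) then gives 19.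

**Further compounds**
F1 | step 4 | 3-ethoxy-4-methylcyclobut-2-en-1-one (racemic) | CCOC1=CC(=O)C1C
F2 | step 4 | 3,5-diethoxy-6-methyl-2-{[(2S,3S)-3-methyl-3-(4-methylpent-3-en-1-yl)oxiran-2-yl]methyl}phenol | CCOc1cc(OCC)c(C[C@@H]2O[C@@]2(C)CCC=C(C)C)c(O)c1C
F3 | step 5 | (2R)-6-ethoxy-2-[(2S)-2-hydroxy-6-methylhept-5-en-2-yl]-7,7-dimethyl-2,3-dihydro-1-benzofuran-4(7H)-one | CCOC1=CC(=O)C2=C(O[C@H](C2)[C@@](C)(O)CCC=C(C)C)C1(C)C
F4 | step 5 | (2R,3S)-3-chloro-7-ethoxy-2,8,8-trimethyl-2-(4-methylpent-3-en-1-yl)-3,4-dihydro-2H-chromen-5(8H)-one | CCOC1=CC(=O)C2=C(O[C@](C)(CCC=C(C)C)[C@@H](Cl)C2)C1(C)C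
F5 | step 7 | (2R,3S)-3-hydroxy-2,8,8-trimethyl-2-(4-methylpent-3-en-1-yl)-3,4-dihydro-2H-chromene-5,7(6H,8H)-dione | O=C1CC(=O)C2=C(O[C@](C)(CCC=C(C)C)[C@@H](O)C2)C1(C)C
F6 | step 7 | (2R,3S)-3,5-dihydroxy-2,8,8-trimethyl-6-[(2R)-2-methylbutanoyl]-2-(4-methylpent-3-en-1-yl)-3,4-dihydro-2H-chromen-7(8H)-one | CC[C@@H](C)C(=O)C1=C(O)C2=C(O[C@](C)(CCC=C(C)C)[C@@H](O)C2)C(C)(C)C1=O
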